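**Retrosynthetic overview**
- The target is unmasked last: one BCl3 operation removes two benzyl ethers and the peri (C5) methyl ether from a fully O-alkylated flavone.
- The 3-OMe is not carried in through a chalcone/flavonol (Algar–Flynn–Oyamada) or Baker–Venkataraman sequence; it is installed by Cu-catalysed C–O coupling on a 3-iodoflavone.
- Key step: ICl-induced demethylative 6-endo iodocyclisation of an aryl ynone whose A-ring is a symmetric pentamethoxyphenyl group, so either ortho-OMe closes to the same chromone.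
- The ynone comes from a B-ring aryl acetylide and a pentamethoxy Weinreb benzamide (ortho-lithiation of pentamethoxybenzene); the alkyne comes from 3,4-bis(benzyloxy)benzaldehyde via Dakin, methylation, Vilsmeier and Ohira–Bestmann steps.
- Ring order: both benzene rings are bought preformed; the pyranone C-ring is the only ring made, formed in the iodocyclisation.

Assumption: the target has no stereocentre (it is achiral), so "single enantiomer" needs no stereocontrol, and pentamethoxybenzene is taken as a catalogue compound.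

**Step 1**
Reactants: 1 3,4-bis(benzyloxy)benzaldehyde
Product: 3 3,4-bis(benzyloxy)phenol, via aryl formate 2 (not isolated)
Conditions: mCPBA, CH2Cl2, 0 °C → rt; aq NaHCO3 wash; then K2CO3 (cat.), MeOH, rt
Reagents that add atoms: mCPBA (3-chloroperoxybenzoic acid), OOC(=O)c1cccc(Cl)c1
Why: Dakin-type Baeyer–Villiger oxidation, in which the electron-rich aryl group migrates to give the formate that is then methanolysed to the phenol; no stereocentre is formed.

**Step 2**
Reactants: 3 3,4-bis(benzyloxy)phenol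
Product: 4 1,2-bis(benzyloxy)-4-methoxybenzene
Conditions: MeI, K2CO3, acetone, reflux
Reagents that add atoms: iodomethane, CI
Why: Williamson ether synthesis on the only free phenol fixes what becomes the 2'-OMe.

**Step 3**
Reactants: 4 1,2-bis(benzyloxy)-4-methoxybenzene
Product: 6 4,5-bis(benzyloxy)-2-methoxybenzaldehyde, via aryl iminium chloride 5 (not isolated)
Conditions: POCl3, DMF, 0 → 70 °C; then ice/H2O
Reagents that add atoms: N,N-dimethylformamide, CN(C)C=O; water, O
Why: Vilsmeier–Haack formylation goes to the position ortho to OMe and para to OBn, as in the formylation of 1,2,4-trimethoxybenzene, because the other activated site is flanked by two alkoxy groups.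

**Step 4**
Reactants: 6 4,5-bis(benzyloxy)-2-methoxybenzaldehyde
Product: 7 1,2-bis(benzyloxy)-4-ethynyl-5-methoxybenzene
Conditions: dimethyl (1-diazo-2-oxopropyl)phosphonate, K2CO3, MeOH, 0 °C → rt
Reagents that add atoms: dimethyl (1-diazo-2-oxopropyl)phosphonate (Ohira–Bestmann reagent), COP(=O)(OC)C(=[N+]=[N-])C(C)=O
Why: Seyferth–Gilbert homologation (Ohira–Bestmann variant) converts the non-enolisable aryl aldehyde into the terminal alkyne under mild base that leaves the benzyl ethers untouched.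

**Step 5**
Reactants: 8 pentamethoxybenzene
Product: 10 N,2,3,4,5,6-hexamethoxy-N-methylbenzamide, via pentamethoxyphenyllithium 9 (not isolated)
Conditions: n-BuLi, TMEDA, THF, 0 °C; then MeN(OMe)COCl, −78 °C → rt
Reagents that add atoms: N-methoxy-N-methylcarbamoyl chloride, CON(C)C(Cl)=O
Why: Directed ortho-metalation of the single ring C–H, flanked by two OMe groups, followed by acylation with the carbamoyl chloride gives the Weinreb amide, whose chelate resists a second addition.

**Step 6**
Reactants: 7 1,2-bis(benzyloxy)-4-ethynyl-5-methoxybenzene; 10 N,2,3,4,5,6-hexamethoxy-N-methylbenzamide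
Product: 13 3-[4,5-bis(benzyloxy)-2-methoxyphenyl]-1-(2,3,4,5,6-pentamethoxyphenyl)prop-2-yn-1-one, via lithium acetylide 11 (not isolated), via lithium hemiaminal chelate 12 (not isolated)
Conditions: 7, n-BuLi, THF, −78 °C; then 10, −78 → 0 °C; quench into cold 1 M HCl
Reagents that add atoms: none
Why: Weinreb ketone synthesis, in which the slim acetylide adds once to the hindered amide and the N,O-chelate (a transient racemic centre) collapses only on acidic quench, which also protonates the released amine so it cannot add to the ynone.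

**Step 7**
Reactants: 13 3-[4,5-bis(benzyloxy)-2-methoxyphenyl]-1-(2,3,4,5,6-pentamethoxyphenyl)prop-2-yn-1-one
Product: 15 2-[4,5-bis(benzyloxy)-2-methoxyphenyl]-3-iodo-5,6,7,8-tetramethoxy-4H-chromen-4-one, via O-methyl oxonium chloride 14 (not isolated)
Conditions: ICl (1.2 equiv), CH2Cl2, −78 °C → rt; aq Na2S2O3 wash
Reagents that add atoms: iodine monochloride, ClI
Why: Larock-type electrophilic iodocyclisation, in which I+ adds at the carbon α to C=O so the cation sits next to the electron-rich B-ring, an A-ring ortho-OMe closes 6-endo-dig (this is favoured over 5-endo benzofuran formation by the B-ring OMe, and the fully substituted A-ring cannot be iodinated) and chloride demethylates the oxonium.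

**Step 8**
Reactants: 15 2-[4,5-bis(benzyloxy)-2-methoxyphenyl]-3-iodo-5,6,7,8-tetramethoxy-4H-chromen-4-one
Product: 16 2-[4,5-bis(benzyloxy)-2-methoxyphenyl]-3,5,6,7,8-pentamethoxy-4H-chromen-4-one
Conditions: CuI (10 mol%), 3,4,7,8-tetramethyl-1,10-phenanthroline (20 mol%), Cs2CO3, MeOH/toluene, 80 °C, sealed tube
Reagents that add atoms: methanol, CO
Why: Proposed new method: Ullmann-type Cu(I)/phenanthroline C–O cross-coupling applied to an α-iodo-enone (3-iodoflavone), in which the activated C3–I bond adds oxidatively to ligated Cu(I) methoxide and C–OMe reductive elimination follows, the closest known reaction type being the Cu/phenanthroline etherification of vinyl and aryl iodides with aliphatic alcohols.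

**Step 9**
Reactants: 16 2-[4,5-bis(benzyloxy)-2-methoxyphenyl]-3,5,6,7,8-pentamethoxy-4H-chromen-4-one
Product: 18 5,4',5'-trihydroxy-3,6,7,8,2'-pentamethoxyflavone [2-(4,5-dihydroxy-2-methoxyphenyl)-5-hydroxy-3,6,7,8-tetramethoxy-4H-chromen-4-one], via boron chelate 17 (not isolated)
Conditions: BCl3 (1 M in CH2Cl2, excess), pentamethylbenzene, CH2Cl2, −78 → 0 °C; then MeOH/H2O
Reagents that add atoms: none
Why: Lewis-acid ether cleavage, in which BCl3 removes both benzyl groups (the benzyl cation is trapped by pentamethylbenzene) and, through the six-membered C4=O···B chelate, only the peri 5-OMe, which ties up the carbonyl and spares the 3-, 6-, 7-, 8- and 2'-OMe groups at ≤0 °C.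

**Compound list**
1 | 3,4-bis(benzyloxy)benzaldehyde | O=Cc1ccc(OCc2ccccc2)c(OCc2ccccc2)c1 | starting material
2 | 3,4-bis(benzyloxy)phenyl formate | O=COc1ccc(OCc2ccccc2)c(OCc2ccccc2)c1 | intermediate
3 | 3,4-bis(benzyloxy)phenol | Oc1ccc(OCc2ccccc2)c(OCc2ccccc2)c1 | intermediate
4 | 1,2-bis(benzyloxy)-4-methoxybenzene | COc1ccc(OCc2ccccc2)c(OCc2ccccc2)c1 | intermediate
5 | N-[4,5-bis(benzyloxy)-2-methoxybenzylidene]-N-methylmethanaminium chloride | COc1cc(OCc2ccccc2)c(OCc2ccccc2)cc1C=[N+](C)C.[Cl-] | intermediate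
6 | 4,5-bis(benzyloxy)-2-methoxybenzaldehyde | COc1cc(OCc2ccccc2)c(OCc2ccccc2)cc1C=O | intermediate
7 | 1,2-bis(benzyloxy)-4-ethynyl-5-methoxybenzene | COc1cc(OCc2ccccc2)c(OCc2ccccc2)cc1C#C | intermediate
8 | pentamethoxybenzene | COc1cc(OC)c(OC)c(OC)c1OC | starting material
9 | (2,3,4,5,6-pentamethoxyphenyl)lithium | [Li]c1c(OC)c(OC)c(OC)c(OC)c1OC | intermediate
10 | N,2,3,4,5,6-hexamethoxy-N-methylbenzamide | CON(C)C(=O)c1c(OC)c(OC)c(OC)c(OC)c1OC | intermediate
11 | lithium [4,5-bis(benzyloxy)-2-methoxyphenyl]acetylide | COc1cc(OCc2ccccc2)c(OCc2ccccc2)cc1C#C[Li] | intermediate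
12 | lithium hemiaminal chelate from 11 and 10 (racemic, transient) | COc1cc(OCc2ccccc2)c(OCc2ccccc2)cc1C#CC(O[Li])(N(C)OC)c1c(OC)c(OC)c(OC)c(OC)c1OC | intermediate
13 | 3-[4,5-bis(benzyloxy)-2-methoxyphenyl]-1-(2,3,4,5,6-pentamethoxyphenyl)prop-2-yn-1-one | COc1cc(OCc2ccccc2)c(OCc2ccccc2)cc1C#CC(=O)c1c(OC)c(OC)c(OC)c(OC)c1OC | intermediate
14 | 2-[4,5-bis(benzyloxy)-2-methoxyphenyl]-3-iodo-5,6,7,8-tetramethoxy-1-methyl-4-oxo-4H-chromen-1-ium chloride | C[O+]1C(-c2cc(OCc3ccccc3)c(OCc3ccccc3)cc2OC)=C(I)C(=O)c2c(OC)c(OC)c(OC)c(OC)c21.[Cl-] | intermediate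
15 | 2-[4,5-bis(benzyloxy)-2-methoxyphenyl]-3-iodo-5,6,7,8-tetramethoxy-4H-chromen-4-one | COc1cc(OCc2ccccc2)c(OCc2ccccc2)cc1-c1oc2c(OC)c(OC)c(OC)c(OC)c2c(=O)c1I | intermediate
16 | 2-[4,5-bis(benzyloxy)-2-methoxyphenyl]-3,5,6,7,8-pentamethoxy-4H-chromen-4-one | COc1cc(OCc2ccccc2)c(OCc2ccccc2)cc1-c1oc2c(OC)c(OC)c(OC)c(OC)c2c(=O)c1OC | intermediate
17 | boron chelate: 5-O-dichloroboryl, 4',5'-O,O-chloroboranediyl derivative of the target | COc1cc2OB(Cl)Oc2cc1-c1oc2c(OC)c(OC)c(OC)c(OB(Cl)Cl)c2c(=O)c1OC | intermediate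
18 | 5,4',5'-trihydroxy-3,6,7,8,2'-pentamethoxyflavone | COc1cc(O)c(O)cc1-c1oc2c(OC)c(OC)c(OC)c(O)c2c(=O)c1OC | target

**Totals**
Total step count: 9. Longest linear sequence: 8 steps (1 → 18 through steps 1, 2, 3, 4, 6, 7, 8, 9); the A-ring branch (step 5) joins at step 6.

**Three steps most likely to fail, with fallbacks**

Step 8 (Cu-catalysed methoxylation) carries the most risk. Methoxide may attack C2 and open the pyranone, or hydrodeiodination may win. The fallback sets out from 15 and reverses the polarity at C3. I/Mg exchange with i-PrMgCl·LiCl (THF, −40 °C) gives the 3-chloromagnesio flavone F3, which is trapped with B(OMe)3 to give the dimethyl flavon-3-ylboronate F4. Oxidation in the same pot with NaBO3·4H2O (THF/H2O) gives the flavonol 2-[4,5-bis(benzyloxy)-2-methoxyphenyl]-3-hydroxy-5,6,7,8-tetramethoxy-4H-chromen-4-one F5. O-Methylation (MeI, K2CO3, acetone) then comes back to the route at 16.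

Step 9 (global BCl3 unmasking) may over-demethylate at the 3-OMe or 6-OMe, or C-benzylate the electron-rich catechol. The fallback sets out from 16 and separates the two deprotections by mechanism. Hydrogenolysis (H2, Pd/C, EtOAc/MeOH) gives 2-(4,5-dihydroxy-2-methoxyphenyl)-3,5,6,7,8-pentamethoxy-4H-chromen-4-one F6. Brønsted-acid peri-demethylation (conc. HCl, EtOH, reflux), which relies on protonation of the C4 carbonyl hydrogen-bonded to O5, then delivers 18 directly.

Step 6 (acetylide addition to the doubly ortho-substituted, twisted Weinreb amide) may be too slow, or the ynone may be lost to conjugate addition of the liberated amine. The fallback sets out from 8: the aryllithium 9 is quenched with DMF instead to give 2,3,4,5,6-pentamethoxybenzaldehyde F1. Lithium acetylide 11 adds to this unhindered aldehyde to give the racemic propargylic alcohol 3-[4,5-bis(benzyloxy)-2-methoxyphenyl]-1-(2,3,4,5,6-pentamethoxyphenyl)prop-2-yn-1-ol F2. Oxidation with MnO2 (CH2Cl2, rt) comes back to the route at 13.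

**Further compounds**
F1 | step 6 | 2,3,4,5,6-pentamethoxybenzaldehyde | O=Cc1c(OC)c(OC)c(OC)c(OC)c1OC
F2 | step 6 | 3-[4,5-bis(benzyloxy)-2-methoxyphenyl]-1-(2,3,4,5,6-pentamethoxyphenyl)prop-2-yn-1-ol (racemic) | COc1cc(OCc2ccccc2)c(OCc2ccccc2)cc1C#CC(O)c1c(OC)c(OC)c(OC)c(OC)c1OC
F3 | step 8 | {2-[4,5-bis(benzyloxy)-2-methoxyphenyl]-5,6,7,8-tetramethoxy-4-oxo-4H-chromen-3-yl}magnesium chloride | COc1cc(OCc2ccccc2)c(OCc2ccccc2)cc1-c1oc2c(OC)c(OC)c(OC)c(OC)c2c(=O)c1[Mg]Cl
F4 | step 8 | dimethyl {2-[4,5-bis(benzyloxy)-2-methoxyphenyl]-5,6,7,8-tetramethoxy-4-oxo-4H-chromen-3-yl}boronate | COc1cc(OCc2ccccc2)c(OCc2ccccc2)cc1-c1oc2c(OC)c(OC)c(OC)c(OC)c2c(=O)c1B(OC)OC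
F5 | step 8 | 2-[4,5-bis(benzyloxy)-2-methoxyphenyl]-3-hydroxy-5,6,7,8-tetramethoxy-4H-chromen-4-one | COc1cc(OCc2ccccc2)c(OCc2ccccc2)cc1-c1oc2c(OC)c(OC)c(OC)c(OC)c2c(=O)c1O
F6 | step 9 | 2-(4,5-dihydroxy-2-methoxyphenyl)-3,5,6,7,8-pentamethoxy-4H-chromen-4-one | COc1cc(O)c(O)cc1-c1oc2c(OC)c(OC)c(OC)c(OC)c2c(=O)c1OC
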